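**Plan**

- Retrosynthesis: (1) the fifteen benzyl ethers come off last; (2) the C4(top)–C8(middle) interflavan bond is cut to a gallocatechin C4 cation equivalent and a protected gallocatechin-(4α→8)-catechin dimer; (3) in the dimer the C3 hydroxyl of the upper unit is traced back to a C–B bond, and ring C of that unit is cut at O1–C2 and C3–C4 into an o-quinone methide and an (E)-alkenylboronate; (4) the o-quinone methide precursor is cut at its C4–C8 bond into 8-lithiocatechin and a salicylaldehyde.
- Enabling feature: in the middle flavan unit, O1, C8a, C4a and C4 (a phenolic oxygen ortho to a benzylic carbon that carries ring A of the lower unit) are the four atoms of an o-quinone methide heterodiene. C2–C3 with its trans aryl/oxygen pair is an (E)-alkene, and the 2,3-trans-3,4-trans pattern of ring C is that of the endo adduct.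
- Forward: catechin is armed at C8 and joined to ring A of the future middle unit, which fixes the 4→8 regiochemistry by a C–C bond before ring C exists. One catalytic [4+2] then builds ring C with C2, C3 and C4; C–B is oxidised to C–OH; the top gallocatechin is attached by Lewis acid 4→8 coupling; hydrogenolysis ends the route.
- Stereochemistry: four centres are bought with (+)-catechin and (+)-gallocatechin. C4 of the middle unit is set by a chiral Brønsted acid, C3 and C2 are relayed from it by the suprafacial endo addition to the E-alkene, the C–B oxidation retains configuration, and C4 of the top unit is set anti to its C3 hydroxyl.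

Key step: step 6

Assumption: one antipode of the acid of step 6 is taken to expose the face of the o-quinone methide leading to the 4α-aryl configuration; that antipode is identified by a test reaction.

**Step 1**
Reactants: 1 (+)-catechin
Product: 3 3,5,7,3',4'-penta-O-benzyl-(+)-catechin, via 5,7,3',4'-tetra-O-benzylcatechin 2 (not isolated)
Conditions: BnBr (6 equiv), K2CO3 (5 equiv), DMF, rt, Ar; then NaH (excess), 0 °C → rt
Reagents that add atoms: benzyl bromide, BrCc1ccccc1
Why: Williamson etherification in two stages, the four phenols under K2CO3 and the C3 alcohol only after NaH is added, so that no free 4'-phenoxide is present under strong base (this avoids ring-opening epimerisation at C2 and C-benzylation of ring A).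

**Step 2**
Reactants: 3 3,5,7,3',4'-penta-O-benzyl-(+)-catechin
Product: 4 8-bromo-3,5,7,3',4'-penta-O-benzyl-(+)-catechin
Conditions: NBS (1.0 equiv), CH2Cl2, −78 °C → rt
Reagents that add atoms: N-bromosuccinimide, O=C1CCC(=O)N1Br
Why: Electrophilic aromatic bromination at C8, the most nucleophilic position of the 5,7-dialkoxychroman ring A, as is established for benzylated flavan-3-ols.

**Step 3**
Reactants: 5 2,4,6-trihydroxybenzaldehyde
Product: 6 2,4-bis(benzyloxy)-6-hydroxybenzaldehyde
Conditions: BnBr (2.1 equiv), K2CO3, DMF, rt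
Reagents that add atoms: benzyl bromide, BrCc1ccccc1
Why: Chemoselective Williamson etherification, since the 4-OH and one of the two equivalent ortho OH groups react while the remaining ortho OH is deactivated by its hydrogen bond to the aldehyde.

**Step 4**
Reactants: 4 8-bromo-3,5,7,3',4'-penta-O-benzyl-(+)-catechin; 6 2,4-bis(benzyloxy)-6-hydroxybenzaldehyde
Product: 9 [2,4-bis(benzyloxy)-6-hydroxyphenyl](penta-O-benzylcatechin-8-yl)methanol (both carbinol epimers), via 8-lithio-penta-O-benzylcatechin 7 (not isolated), via sodium 3,5-bis(benzyloxy)-2-formylphenoxide 8 (not isolated)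
Conditions: 4, n-BuLi (1.05 equiv), THF, −78 °C; then 8 (from 6, NaH, THF, 0 °C), −78 → 0 °C; H2O quench; crude product filtered through Et3N-deactivated silica
Reagents that add atoms: none
Why: Bromine–lithium exchange followed by 1,2-addition of the aryllithium to the aldehyde, whose phenol is masked as its sodium salt so that it cannot quench the organometallic; the new carbinol centre is formed unselectively, which is of no consequence as it becomes sp2 in step 6.

**Step 5**
Reactants: 10 3,4,5-tris(benzyloxy)benzaldehyde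
Product: 11 (E)-2-[2-(3,4,5-tris(benzyloxy)phenyl)ethenyl]-4,4,5,5-tetramethyl-1,3,2-dioxaborolane
Conditions: CH2(Bpin)2 (1.2 equiv), LiTMP (lithium 2,2,6,6-tetramethylpiperidide, 1.2 equiv), THF, 0 °C; then 10, −78 °C → rt
Reagents that add atoms: bis(pinacolatoboryl)methane, CC1(C)OB(CB2OC(C)(C)C(C)(C)O2)OC1(C)C
Why: Boron-Wittig olefination, in which the lithiated geminal bis(boronate) adds to the aldehyde and syn elimination of the boron–oxygen fragment should give the E-alkenylboronate.

**Step 6**
Reactants: 9 [2,4-bis(benzyloxy)-6-hydroxyphenyl](penta-O-benzylcatechin-8-yl)methanol; 11 (E)-2-[2-(3,4,5-tris(benzyloxy)phenyl)ethenyl]-4,4,5,5-tetramethyl-1,3,2-dioxaborolane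
Product: 13 5,7,3',4',5'-penta-O-benzyl-3-deoxy-3-(pinacolatoboryl)gallocatechin-(4α→8)-3,5,7,3',4'-penta-O-benzylcatechin, via E-o-quinone methide 12 (not isolated)
Conditions: 11 (1.5 equiv), 3,3'-bis(2,4,6-triisopropylphenyl)-1,1'-binaphthyl-2,2'-diyl N-triflylphosphoramide (10 mol %, the enantiomer that furnishes the 4α-aryl configuration), 5 Å MS, PhMe, 0 °C → rt
Reagents that add atoms: none
Why: Proposed new method: the acid dehydrates 9 to the E-configured o-quinone methide 12 (in its protonated form a contact ion pair of the diarylmethyl cation with the chiral phosphoramide anion held at the C8a oxygen), and 11 adds across O1=C8a–C4a=C4 in an asynchronous inverse-electron-demand oxa-[4+2] in which C3–C4 bonding runs ahead and O1–C2 closure follows; the closest known reaction type is the chiral N-triflylphosphoramide-catalysed [4+2] of o-hydroxybenzhydrol-derived o-quinone methides with styrenes to give 2,4-cis-2,4-diarylchromans, whereas an alkenylboronate has not been used as the 2π partner. Ring C is closed by intermolecular cycloaddition (at the stepwise limit by six-membered collapse of the phenol oxygen onto the C2 benzylic cation). C4 is set by the catalyst, whose 3,3'-aryl groups shield one face of the bound o-quinone methide while the remote catechin centres exert little bias, and C3 and C2 are relayed from C4 by the suprafacial endo addition (aryl under the dienone, boryl group exo) to the E-alkene, which gives 2,4-cis and 2,3-trans and hence 3,4-trans. The step needs O1-to-C2/C4-to-C3 regioselectivity, which boron secures: attack at the boron-bearing carbon places the charge on the benzylic carbon β to boron and the alternative α-boryl cation is disfavoured, the opposite of what an enol ether would give. Ring closure should outrun loss of boron (net alkenyl transfer) because the pinacol ester has no exchangeable ligand for ate-complex formation and O1 is delivered intramolecularly; the Z isomer of 12 should be unreactive since its inside aryl group blocks the diene termini, and the other two ring A oxygens are benzylated so that only O1 can close.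

**Step 7**
Reactants: 13 5,7,3',4',5'-penta-O-benzyl-3-deoxy-3-(pinacolatoboryl)gallocatechin-(4α→8)-3,5,7,3',4'-penta-O-benzylcatechin
Product: 14 5,7,3',4',5'-penta-O-benzylgallocatechin-(4α→8)-3,5,7,3',4'-penta-O-benzylcatechin
Conditions: H2O2 (30 % aq), NaOH (aq), THF, 0 °C → rt
Reagents that add atoms: hydrogen peroxide, OO
Why: Oxidation of the secondary alkylboronate through 1,2-migration of carbon from boron to oxygen in the hydroperoxide ate complex, which proceeds with retention and so gives the 3β-hydroxyl (2,3-trans, 3,4-trans).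

**Step 8**
Reactants: 15 (+)-gallocatechin
Product: 16 5,7,3',4',5'-penta-O-benzyl-(+)-gallocatechin
Conditions: BnBr (5.5 equiv), K2CO3, DMF, rt, Ar
Reagents that add atoms: benzyl bromide, BrCc1ccccc1
Why: Phenol-selective Williamson etherification, as K2CO3 does not deprotonate the C3 alcohol, run under argon to protect the pyrogallol ring from oxidation.

**Step 9**
Reactants: 16 5,7,3',4',5'-penta-O-benzyl-(+)-gallocatechin
Product: 17 (2R,3S,4S)-5,7,3',4',5'-penta-O-benzyl-4-(2-ethoxyethoxy)gallocatechin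
Conditions: DDQ (2 equiv), 2-ethoxyethanol (excess), CH2Cl2, rt
Reagents that add atoms: 2-ethoxyethanol, CCOCCO
Why: DDQ benzylic oxidation, in which hydride abstraction at C4 (activated by the 5- and 7-alkoxy groups) gives a cation that the alcohol traps, expected mainly as the 4β ether; the C4 configuration is immaterial because it is ionised again in step 10.

**Step 10**
Reactants: 14 5,7,3',4',5'-penta-O-benzylgallocatechin-(4α→8)-3,5,7,3',4'-penta-O-benzylcatechin; 17 (2R,3S,4S)-5,7,3',4',5'-penta-O-benzyl-4-(2-ethoxyethoxy)gallocatechin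
Product: 18 pentadeca-O-benzylprodelphinidin C2
Conditions: AgOTf (1 equiv), CH2Cl2, rt, 14 and 17 equimolar
Reagents that add atoms: none
Why: Lewis acid ionisation of the chelating 2-ethoxyethoxy group gives the C4 benzylic cation, which undergoes Friedel–Crafts attack by C8 of the upper unit of 14 (its most nucleophilic free position) on the face anti to the C3 hydroxyl of the electrophile, so the new centre should be 3,4-trans (4α).

**Step 11**
Reactants: 18 pentadeca-O-benzylprodelphinidin C2
Product: 19 Prodelphinidin C2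
Conditions: H2 (1 atm), Pd(OH)2/C (20 wt %), THF/MeOH/H2O, rt; Sephadex LH-20
Reagents that add atoms: none
Why: Hydrogenolysis of all fifteen benzyl ethers under neutral conditions, under which the cyclic O1–C2 ethers and the interflavan C–C bonds should persist and no stereocentre is touched.

**Compound list**

1 | (+)-catechin, (2R,3S) | Oc1cc(O)c2c(c1)O[C@H](c1ccc(O)c(O)c1)[C@@H](O)C2 | starting material
2 | 5,7,3',4'-tetra-O-benzyl-(+)-catechin | O(Cc3ccccc3)c1cc(OCc3ccccc3)c2c(c1)O[C@H](c1ccc(OCc3ccccc3)c(OCc3ccccc3)c1)[C@@H](O)C2 | intermediate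
3 | 3,5,7,3',4'-penta-O-benzyl-(+)-catechin | O(Cc3ccccc3)c1cc(OCc3ccccc3)c2c(c1)O[C@H](c1ccc(OCc3ccccc3)c(OCc3ccccc3)c1)[C@@H](OCc3ccccc3)C2 | intermediate
4 | 8-bromo-3,5,7,3',4'-penta-O-benzyl-(+)-catechin | O(Cc3ccccc3)c1cc(OCc3ccccc3)c2c(c1Br)O[C@H](c1ccc(OCc3ccccc3)c(OCc3ccccc3)c1)[C@@H](OCc3ccccc3)C2 | intermediate
5 | 2,4,6-trihydroxybenzaldehyde | O=Cc1c(O)cc(O)cc1O | starting material
6 | 2,4-bis(benzyloxy)-6-hydroxybenzaldehyde | O=Cc1c(O)cc(OCc2ccccc2)cc1OCc1ccccc1 | intermediate
7 | 8-lithio-3,5,7,3',4'-penta-O-benzylcatechin | O(Cc3ccccc3)c1cc(OCc3ccccc3)c2c(c1[Li])O[C@H](c1ccc(OCc3ccccc3)c(OCc3ccccc3)c1)[C@@H](OCc3ccccc3)C2 | intermediate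
8 | sodium 3,5-bis(benzyloxy)-2-formylphenoxide | [Na+].[O-]c1cc(OCc2ccccc2)cc(OCc2ccccc2)c1C=O | intermediate
9 | [2,4-bis(benzyloxy)-6-hydroxyphenyl](penta-O-benzylcatechin-8-yl)methanol, both carbinol epimers | OC(c1c(O)cc(OCc3ccccc3)cc1OCc1ccccc1)c1c(OCc3ccccc3)cc(OCc3ccccc3)c2c1O[C@H](c1ccc(OCc3ccccc3)c(OCc3ccccc3)c1)[C@@H](OCc3ccccc3)C2 | intermediate
10 | 3,4,5-tris(benzyloxy)benzaldehyde | O=Cc1cc(OCc2ccccc2)c(OCc2ccccc2)c(OCc2ccccc2)c1 | starting material
11 | (E)-2-[2-(3,4,5-tris(benzyloxy)phenyl)ethenyl]-4,4,5,5-tetramethyl-1,3,2-dioxaborolane | CC1(C)OB(/C=C/c2cc(OCc3ccccc3)c(OCc3ccccc3)c(OCc3ccccc3)c2)OC1(C)C | intermediate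
12 | (E)-3,5-bis(benzyloxy)-6-[(penta-O-benzylcatechin-8-yl)methylidene]cyclohexa-2,4-dien-1-one (o-quinone methide) | O=C1C=C(OCc3ccccc3)C=C(OCc3ccccc3)/C1=C\c1c(OCc3ccccc3)cc(OCc3ccccc3)c2c1O[C@H](c1ccc(OCc3ccccc3)c(OCc3ccccc3)c1)[C@@H](OCc3ccccc3)C2 | intermediate
13 | 5,7,3',4',5'-penta-O-benzyl-3-deoxy-3-(pinacolatoboryl)gallocatechin-(4α→8)-3,5,7,3',4'-penta-O-benzylcatechin; new ring has 2α-aryl, 3β-boryl, 4α-aryl | c1c(OCc3ccccc3)cc(OCc3ccccc3)c2c1O[C@H](c1cc(OCc3ccccc3)c(OCc3ccccc3)c(OCc3ccccc3)c1)[C@@H](B3OC(C)(C)C(C)(C)O3)[C@@H]2c1c(OCc3ccccc3)cc(OCc3ccccc3)c2c1O[C@H](c1ccc(OCc3ccccc3)c(OCc3ccccc3)c1)[C@@H](OCc3ccccc3)C2 | intermediate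
14 | 5,7,3',4',5'-penta-O-benzylgallocatechin-(4α→8)-3,5,7,3',4'-penta-O-benzylcatechin; upper unit 2R,3S,4S with free 3-OH | c1c(OCc3ccccc3)cc(OCc3ccccc3)c2c1O[C@H](c1cc(OCc3ccccc3)c(OCc3ccccc3)c(OCc3ccccc3)c1)[C@@H](O)[C@@H]2c1c(OCc3ccccc3)cc(OCc3ccccc3)c2c1O[C@H](c1ccc(OCc3ccccc3)c(OCc3ccccc3)c1)[C@@H](OCc3ccccc3)C2 | intermediate
15 | (+)-gallocatechin, (2R,3S) | Oc1cc(O)c2c(c1)O[C@H](c1cc(O)c(O)c(O)c1)[C@@H](O)C2 | starting material
16 | 5,7,3',4',5'-penta-O-benzyl-(+)-gallocatechin | O(Cc3ccccc3)c1cc(OCc3ccccc3)c2c(c1)O[C@H](c1cc(OCc3ccccc3)c(OCc3ccccc3)c(OCc3ccccc3)c1)[C@@H](O)C2 | intermediate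
17 | (2R,3S,4S)-5,7,3',4',5'-penta-O-benzyl-4-(2-ethoxyethoxy)gallocatechin | O(Cc3ccccc3)c1cc(OCc3ccccc3)c2c(c1)O[C@H](c1cc(OCc3ccccc3)c(OCc3ccccc3)c(OCc3ccccc3)c1)[C@@H](O)[C@H]2OCCOCC | intermediate
18 | pentadeca-O-benzylprodelphinidin C2 (all phenols and the 3-OH of the lower unit benzylated; 3-OH of the top and middle units free) | O(Cc3ccccc3)c1cc(OCc3ccccc3)c2c(c1)O[C@H](c1cc(OCc3ccccc3)c(OCc3ccccc3)c(OCc3ccccc3)c1)[C@@H](O)[C@@H]2c1c(OCc3ccccc3)cc(OCc3ccccc3)c2c1O[C@H](c1cc(OCc3ccccc3)c(OCc3ccccc3)c(OCc3ccccc3)c1)[C@@H](O)[C@@H]2c1c(OCc3ccccc3)cc(OCc3ccccc3)c2c1O[C@H](c1ccc(OCc3ccccc3)c(OCc3ccccc3)c1)[C@@H](OCc3ccccc3)C2 | intermediate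
19 | Prodelphinidin C2, gallocatechin-(4α→8)-gallocatechin-(4α→8)-catechin | Oc1cc(O)c2c(c1)O[C@H](c1cc(O)c(O)c(O)c1)[C@@H](O)[C@@H]2c1c(O)cc(O)c2c1O[C@H](c1cc(O)c(O)c(O)c1)[C@@H](O)[C@@H]2c1c(O)cc(O)c2c1O[C@H](c1ccc(O)c(O)c1)[C@@H](O)C2 | target

**Step count**

Total step count: 11. Longest linear sequence: 7 steps (steps 1, 2, 4, 6, 7, 10, 11).

**Steps most likely to fail**

Step 6. After C3–C4 bonding the β-boryl benzylic cation may lose boron (net alkenyl transfer to C4) instead of closing O1–C2, the weakly nucleophilic alkenylboronate may add too slowly to the donor-stabilised o-quinone methide, or facial discrimination may be weak. The fallback uses known chemistry and sets out from 10 and 9. Ohira–Bestmann homologation of 10 (dimethyl (1-diazo-2-oxopropyl)phosphonate, K2CO3, MeOH) should give 5-ethynyl-1,2,3-tris(benzyloxy)benzene F1. The acid-catalysed [4+2] of the o-quinone methide from 9 with this arylalkyne (the appropriate enantiomer of the same chiral acid, PhMe) should give, through an aryl-stabilised vinyl cation that closes onto O1, the 2,4-diaryl-4H-chromene F2. Hydroboration of the enol ether double bond of F2 (BH3·SMe2, THF) from the face anti to the C4 aryl group, followed by NaOH/H2O2, should then install H at C2 and OH at C3 with the 2,3-trans-3,4-trans pattern. The fallback comes back to the route at 14.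

Step 4. Addition between two di-ortho-substituted partners may be slow enough for the aryllithium to be lost by proton transfer from a neighbouring benzyl ether, and the very acid-labile benzhydrol may ionise and oligomerise during isolation. The fallback sets out from 4: the aryllithium 7 is quenched with DMF to give 8-formyl-3,5,7,3',4'-penta-O-benzylcatechin F3. Phenylboronic acid-templated ortho-hydroxyalkylation of commercial 3,5-bis(benzyloxy)phenol with F3 (PhB(OH)2, cat. EtCO2H, PhMe, reflux, water removal) should give the 2-phenyl-4H-1,3,2-benzodioxaborin F4, a neutral and chromatographable store of the same o-quinone methide. Under the acid of step 6, F4 should release 12, so the fallback comes back to the route at 12 and hence at 13.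

Step 10. The electrophile may condense with itself through its own C8, the product may be extended further at C8 of its new top unit, and attack at the C6 positions may compete. The fallback blocks C8 of the electrophile and sets out from 16. Bromination (NBS, CH2Cl2, −78 °C) should give 8-bromo-5,7,3',4',5'-penta-O-benzylgallocatechin F5. DDQ with 2-ethoxyethanol should give its 4-(2-ethoxyethoxy) derivative F6. Coupling of F6 with 14 (TMSOTf, CH2Cl2, −78 °C) should give the 8-bromo protected trimer F7, which can neither self-condense nor grow. Hydrogenolysis of F7 with H2, Pd(OH)2/C and Et3N should remove the bromine together with the benzyl groups, so the fallback comes back to the route at 19.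

**Further compounds**

F1 | step 6 | 5-ethynyl-1,2,3-tris(benzyloxy)benzene | C#Cc1cc(OCc2ccccc2)c(OCc2ccccc2)c(OCc2ccccc2)c1
F2 | step 6 | 5,7-bis(benzyloxy)-2-[3,4,5-tris(benzyloxy)phenyl]-4-(penta-O-benzylcatechin-8-yl)-4H-chromene, C4 as in 14 | c1c(OCc3ccccc3)cc(OCc3ccccc3)c2c1OC(c1cc(OCc3ccccc3)c(OCc3ccccc3)c(OCc3ccccc3)c1)=C[C@@H]2c1c(OCc3ccccc3)cc(OCc3ccccc3)c2c1O[C@H](c1ccc(OCc3ccccc3)c(OCc3ccccc3)c1)[C@@H](OCc3ccccc3)C2
F3 | step 4 | 8-formyl-3,5,7,3',4'-penta-O-benzyl-(+)-catechin | O(Cc3ccccc3)c1cc(OCc3ccccc3)c2c(c1C=O)O[C@H](c1ccc(OCc3ccccc3)c(OCc3ccccc3)c1)[C@@H](OCc3ccccc3)C2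
F4 | step 4 | 5,7-bis(benzyloxy)-2-phenyl-4-(penta-O-benzylcatechin-8-yl)-4H-1,3,2-benzodioxaborin, both C4 epimers | O(Cc3ccccc3)c1cc(OCc3ccccc3)c2c(c1)OB(c1ccccc1)OC2c1c(OCc3ccccc3)cc(OCc3ccccc3)c2c1O[C@H](c1ccc(OCc3ccccc3)c(OCc3ccccc3)c1)[C@@H](OCc3ccccc3)C2
F5 | step 10 | 8-bromo-5,7,3',4',5'-penta-O-benzyl-(+)-gallocatechin | O(Cc3ccccc3)c1cc(OCc3ccccc3)c2c(c1Br)O[C@H](c1cc(OCc3ccccc3)c(OCc3ccccc3)c(OCc3ccccc3)c1)[C@@H](O)C2
F6 | step 10 | (2R,3S,4S)-8-bromo-5,7,3',4',5'-penta-O-benzyl-4-(2-ethoxyethoxy)gallocatechin | O(Cc3ccccc3)c1cc(OCc3ccccc3)c2c(c1Br)O[C@H](c1cc(OCc3ccccc3)c(OCc3ccccc3)c(OCc3ccccc3)c1)[C@@H](O)[C@H]2OCCOCC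
F7 | step 10 | 8-bromo (top unit) pentadeca-O-benzylprodelphinidin C2 | O(Cc3ccccc3)c1cc(OCc3ccccc3)c2c(c1Br)O[C@H](c1cc(OCc3ccccc3)c(OCc3ccccc3)c(OCc3ccccc3)c1)[C@@H](O)[C@@H]2c1c(OCc3ccccc3)cc(OCc3ccccc3)c2c1O[C@H](c1cc(OCc3ccccc3)c(OCc3ccccc3)c(OCc3ccccc3)c1)[C@@H](O)[C@@H]2c1c(OCc3ccccc3)cc(OCc3ccccc3)c2c1O[C@H](c1ccc(OCc3ccccc3)c(OCc3ccccc3)c1)[C@@H](OCc3ccccc3)C2
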